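**Retrosynthetic overview**
- The target is reached by loss of EtOH, enolisation and desilylation from a cis-fused pyrano-cyclohexanetrione. That bicycle is the intramolecular inverse-electron-demand hetero-Diels–Alder adduct of an acyclic ene-trione (α-methoxy enone as 1-oxadiene, β-ethoxy enone as 2π partner, four-atom tether through C7). Rings A and B form together in this step.
- The ene-trione comes from oxidative opening of a 2-acyl-4-methoxy-5-alkylfuran (masked cis-ene-dione).
- The furyl ketone, the β-ethoxy enone and the C7 butyrate are assembled on the pivalaldehyde acetal of (R)-lactic acid: enolate aldol with (E)-3-ethoxyacrolein sets C7, the lactone carbonyl is then transferred to a 5-lithiofuran, followed by oxidation and butyrylation.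
- The furan comes from 3-methoxyfuran and a protected 3-iodopropanol.

Assumption: (R)-lactic acid, 3-methoxyfuran and (2E)-3-ethoxyprop-2-enal are bought; the carbinol centre formed next to C7 in step 3 is carried as an epimer mixture because step 4 removes it.

**Route**

Step 1
Reactants: 1 (R)-lactic acid; 2 pivalaldehyde
Product: 3 (2R,5R)-2-tert-butyl-5-methyl-1,3-dioxolan-4-one
Conditions: TsOH·H2O (cat.), H2SO4 (cat.), pentane, reflux, Dean–Stark; recrystallise from pentane–Et2O, −78 °C
Reagents that add atoms: none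
Why: Acid-catalysed acetalisation (Seebach dioxolanone formation) under thermodynamic control gives mainly the cis acetal, so the lactate stereocentre fixes the new acetal centre, and cold crystallisation removes the minor trans isomer.

Step 2
Reactants: 4 3-methoxyfuran; 5 tert-butyl(3-iodopropoxy)dimethylsilane
Product: 7 tert-butyl[3-(3-methoxyfuran-2-yl)propoxy]dimethylsilane, via 2-lithio-3-methoxyfuran 6 (not isolated)
Conditions: n-BuLi, THF, −78 to 0 °C; then 5, DMPU, −78 °C to rt
Reagents that add atoms: none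
Why: Directed α-lithiation at C2 (between the ring oxygen and the methoxy group) followed by SN2 alkylation of the furyllithium with the primary iodide.

Step 3
Reactants: 3 (2R,5R)-2-tert-butyl-5-methyl-1,3-dioxolan-4-one; 8 (2E)-3-ethoxyprop-2-enal; 7 tert-butyl[3-(3-methoxyfuran-2-yl)propoxy]dimethylsilane
Product: 12 (2S,4E)-1-[5-(3-{[tert-butyl(dimethyl)silyl]oxy}propyl)-4-methoxyfuran-2-yl]-5-ethoxy-2,3-dihydroxy-2-methylpent-4-en-1-one (C3 epimers), via lithium dioxolanone enolate 9 (not isolated), via lithium aldolate 10 (not isolated), via 5-lithiofuran 11 (not isolated)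
Conditions: LiN(i-Pr)2, THF, −78 °C; 8, −78 °C; then 11 (from 7, n-BuLi, THF, −78 to 0 °C), −78 to −30 °C; AcOH, −78 °C
Reagents that add atoms: none
Why: Seebach self-regeneration-of-stereocentre aldol in which the aldehyde attacks the enolate anti to the tert-butyl group, so the lactate-derived acetal centre sets C7 with overall retention, after which the furyllithium undergoes acyl substitution at the activated lactone (the only electrophile left beside the alkoxide) and pivalaldehyde is released on work-up.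

Step 4
Reactants: 12 (2S,4E)-1-[5-(3-{[tert-butyl(dimethyl)silyl]oxy}propyl)-4-methoxyfuran-2-yl]-5-ethoxy-2,3-dihydroxy-2-methylpent-4-en-1-one
Product: 13 (2S,4E)-1-[5-(3-{[tert-butyl(dimethyl)silyl]oxy}propyl)-4-methoxyfuran-2-yl]-5-ethoxy-2-hydroxy-2-methylpent-4-ene-1,3-dione
Conditions: IBX, NaHCO3, DMSO, rt
Reagents that add atoms: none
Why: IBX oxidation of the secondary allylic alcohol to the vinylogous ester without glycol cleavage; the tertiary alcohol is inert and both carbinol epimers converge.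

Step 5
Reactants: 13 (2S,4E)-1-[5-(3-{[tert-butyl(dimethyl)silyl]oxy}propyl)-4-methoxyfuran-2-yl]-5-ethoxy-2-hydroxy-2-methylpent-4-ene-1,3-dione
Product: 14 (2S,4E)-1-[5-(3-{[tert-butyl(dimethyl)silyl]oxy}propyl)-4-methoxyfuran-2-yl]-5-ethoxy-2-methyl-1,3-dioxopent-4-en-2-yl butanoate
Conditions: (PrCO)2O, Et3N, DMAP (cat.), CH2Cl2, 0 °C to rt
Reagents that add atoms: butyric anhydride, CCCC(=O)OC(=O)CCC
Why: DMAP-catalysed (Steglich-type) acylation of the tertiary α-ketol, the same kind of esterification that works on the tertiary 7-hydroxyl of azaphilones; C7 has no α-hydrogen and cannot epimerise.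

Step 6
Reactants: 14 (2S,4E)-1-[5-(3-{[tert-butyl(dimethyl)silyl]oxy}propyl)-4-methoxyfuran-2-yl]-5-ethoxy-2-methyl-1,3-dioxopent-4-en-2-yl butanoate
Product: 18 (7S)-5-hydroxy-3-(3-hydroxypropyl)-4-methoxy-7-methyl-6,8-dioxo-7,8-dihydro-6H-isochromen-7-yl butanoate (target), via ene-trione 15 (not isolated), via hetero-Diels–Alder cycloadduct 16 (not isolated), via silyl-protected azaphilone 17 (not isolated)
Conditions: DMDO, acetone–CH2Cl2, −78 to −20 °C; evaporate; toluene, 80 °C; then TsOH·H2O (cat.), MeOH, rt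
Reagents that add atoms: dimethyldioxirane (DMDO), CC1(C)OO1
Why: DMDO opens the electron-rich furan to the cis-ene-trione, whose α-methoxy enone (a 1-oxadiene activated by the adjacent 1,2-dione and held four atoms from the electron-rich β-ethoxy-enone C=C) undergoes an intramolecular inverse-electron-demand hetero-Diels–Alder reaction that closes rings A and B at once, after which acid-catalysed loss of EtOH, enolisation of the C5 ketone and methanolysis of the silyl ether give the azaphilone while the quaternary C7 centre is untouched.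

**Compound list**

1 | (R)-lactic acid | C[C@@H](O)C(=O)O | starting material
2 | pivalaldehyde | CC(C)(C)C=O | starting material
3 | (2R,5R)-2-tert-butyl-5-methyl-1,3-dioxolan-4-one | C[C@H]1O[C@@H](C(C)(C)C)OC1=O | intermediate
4 | 3-methoxyfuran | COc1ccoc1 | starting material
5 | tert-butyl(3-iodopropoxy)dimethylsilane | CC(C)(C)[Si](C)(C)OCCCI | starting material
6 | (3-methoxyfuran-2-yl)lithium | [Li]c1occc1OC | intermediate
7 | tert-butyl[3-(3-methoxyfuran-2-yl)propoxy]dimethylsilane | COc1ccoc1CCCO[Si](C)(C)C(C)(C)C | intermediate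
8 | (2E)-3-ethoxyprop-2-enal | CCO/C=C/C=O | starting material
9 | lithium (2R)-2-tert-butyl-5-methyl-1,3-dioxol-4-olate | [Li]OC1=C(C)O[C@@H](C(C)(C)C)O1 | intermediate
10 | lithium (2E)-1-[(2R,4S)-2-tert-butyl-4-methyl-5-oxo-1,3-dioxolan-4-yl]-3-ethoxyprop-2-en-1-olate (carbinol epimers) | CCO/C=C/C(O[Li])[C@]1(C)O[C@@H](C(C)(C)C)OC1=O | intermediate
11 | [5-(3-{[tert-butyl(dimethyl)silyl]oxy}propyl)-4-methoxyfuran-2-yl]lithium | [Li]c1cc(OC)c(CCCO[Si](C)(C)C(C)(C)C)o1 | intermediate
12 | (2S,4E)-1-[5-(3-{[tert-butyl(dimethyl)silyl]oxy}propyl)-4-methoxyfuran-2-yl]-5-ethoxy-2,3-dihydroxy-2-methylpent-4-en-1-one (C3 epimers) | CCO/C=C/C(O)[C@](C)(O)C(=O)c1cc(OC)c(CCCO[Si](C)(C)C(C)(C)C)o1 | intermediate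
13 | (2S,4E)-1-[5-(3-{[tert-butyl(dimethyl)silyl]oxy}propyl)-4-methoxyfuran-2-yl]-5-ethoxy-2-hydroxy-2-methylpent-4-ene-1,3-dione | CCO/C=C/C(=O)[C@](C)(O)C(=O)c1cc(OC)c(CCCO[Si](C)(C)C(C)(C)C)o1 | intermediate
14 | (2S,4E)-1-[5-(3-{[tert-butyl(dimethyl)silyl]oxy}propyl)-4-methoxyfuran-2-yl]-5-ethoxy-2-methyl-1,3-dioxopent-4-en-2-yl butanoate | CCCC(=O)O[C@@](C)(C(=O)/C=C/OCC)C(=O)c1cc(OC)c(CCCO[Si](C)(C)C(C)(C)C)o1 | intermediate
15 | (1E,4S,7E)-12-{[tert-butyl(dimethyl)silyl]oxy}-1-ethoxy-8-methoxy-4-methyl-3,5,6,9-tetraoxododeca-1,7-dien-4-yl butanoate (cis-ene-dione: the two ketone carbons are cis across C7=C8) | CCCC(=O)O[C@@](C)(C(=O)/C=C/OCC)C(=O)C(=O)/C=C(OC)\C(=O)CCCO[Si](C)(C)C(C)(C)C | intermediate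
16 | (7S)-3-(3-{[tert-butyl(dimethyl)silyl]oxy}propyl)-1-ethoxy-4-methoxy-7-methyl-5,6,8-trioxo-4a,5,6,7,8,8a-hexahydro-1H-isochromen-7-yl butanoate (cis-fused, C1 epimers) | CCCC(=O)O[C@@]1(C)C(=O)C2C(OCC)OC(CCCO[Si](C)(C)C(C)(C)C)=C(OC)C2C(=O)C1=O | intermediate
17 | (7S)-3-(3-{[tert-butyl(dimethyl)silyl]oxy}propyl)-5-hydroxy-4-methoxy-7-methyl-6,8-dioxo-7,8-dihydro-6H-isochromen-7-yl butanoate | CCCC(=O)O[C@@]1(C)C(=O)C2=COC(CCCO[Si](C)(C)C(C)(C)C)=C(OC)C2=C(O)C1=O | intermediate
18 | (7S)-5-hydroxy-3-(3-hydroxypropyl)-4-methoxy-7-methyl-6,8-dioxo-7,8-dihydro-6H-isochromen-7-yl butanoate | CCCC(=O)O[C@@]1(C)C(=O)C2=COC(CCCO)=C(OC)C2=C(O)C1=O | target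

**Totals**

Total step count: 6. Longest linear sequence: 5 steps (steps 2, 3, 4, 5, 6 from 4, or steps 1, 3, 4, 5, 6 from 1).

**Steps most likely to fail**

Step 6. The methoxy group on the oxadiene and the push-pull character of the 2π partner both slow the cycloaddition, and 15 may decompose before it cyclises. The fallback sets out from 15 and comes back at 17. Hydrolyse the vinylogous ester of 15 on oxalic-acid-doped wet silica gel to the hydroxymethylene ketone F1. Its 1,3-dicarbonyl carbon is far more nucleophilic, and catalytic Et3N closes ring A by a 6-exo Michael addition onto the ene-dione to give the formyl triketone F2. PPTS in toluene then closes ring B by cyclodehydration (ketone enol oxygen onto the aldehyde) and enolisation to 17, which the last operation of step 6 (TsOH·H2O, MeOH) converts into 18.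

Step 3. The furyllithium may add twice, or the hindered lactone may react too slowly next to a labile aldolate. The fallback sets out from 10 and comes back at 12. Quench 10 with AcOH and isolate the neutral aldol adduct F3. Open its activated lactone with MeNHOMe·HCl and i-PrMgCl (THF, −20 to 0 °C) to the Weinreb amide F4, with loss of pivalaldehyde. Treating F4 with excess 11 (THF, −78 to 0 °C) gives 12 through a chelated tetrahedral intermediate that cannot add a second time.

Step 4. The ene-diol 12 carries an acid-labile γ-hydroxy enol ether and a 1,2-diol, so oxidation may be accompanied by allylic transposition or cleavage. The fallback sets out from 9 and comes back at 13, bringing C8 in at the ketone oxidation level. Acylate 9 with the Weinreb amide F5 (made from commercial (E)-3-ethoxyacryloyl chloride, MeNHOMe·HCl and pyridine). The chelated lithium hemiaminal adduct F6 keeps the new carbonyl masked while 11 is added to the lactone in the same flask. The AcOH quench releases both carbonyls and gives 13 directly, without 12 and without an oxidation.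

**Further compounds**

F1 | step 6 | (1Z,4S,7E)-12-{[tert-butyl(dimethyl)silyl]oxy}-1-hydroxy-8-methoxy-4-methyl-3,5,6,9-tetraoxododeca-1,7-dien-4-yl butanoate | CCCC(=O)O[C@@](C)(C(=O)/C=C\O)C(=O)C(=O)/C=C(OC)\C(=O)CCCO[Si](C)(C)C(C)(C)C
F2 | step 6 | (1S)-4-(5-{[tert-butyl(dimethyl)silyl]oxy}-1-methoxy-2-oxopentyl)-3-formyl-1-methyl-2,5,6-trioxocyclohexyl butanoate | CCCC(=O)O[C@@]1(C)C(=O)C(C=O)C(C(OC)C(=O)CCCO[Si](C)(C)C(C)(C)C)C(=O)C1=O
F3 | step 3 | (2R,5S)-2-tert-butyl-5-[(2E)-3-ethoxy-1-hydroxyprop-2-en-1-yl]-5-methyl-1,3-dioxolan-4-one | CCO/C=C/C(O)[C@]1(C)O[C@@H](C(C)(C)C)OC1=O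
F4 | step 3 | (2S,4E)-5-ethoxy-2,3-dihydroxy-N-methoxy-N,2-dimethylpent-4-enamide | CCO/C=C/C(O)[C@](C)(O)C(=O)N(C)OC
F5 | step 4 | (2E)-3-ethoxy-N-methoxy-N-methylprop-2-enamide | CCO/C=C/C(=O)N(C)OC
F6 | step 4 | lithium (2E)-1-[(2R,4S)-2-tert-butyl-4-methyl-5-oxo-1,3-dioxolan-4-yl]-3-ethoxy-1-[methoxy(methyl)amino]prop-2-en-1-olate | CCO/C=C/C(O[Li])(N(C)OC)[C@]1(C)O[C@@H](C(C)(C)C)OC1=O
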